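**Assumption:** the SMILES has no stereocentre and no descriptor for the 8,8' biaryl axis, so the target is made as the constitutionally defined compound with the axis uncontrolled (racemic if rotation is slow); no stereocentre has to be set.

## Retrosynthetic overview

1. Target 15 ⇐ global O-demethylation of the octamethyl ether 14.
2. Both pyranone rings (rings C) of 14 are closed last and together, from bis(2-aryl-3,3-dimethoxypropanone) 12; 12 ⇐ oxidative 1,2-aryl shift of bis-chalcone 11.
3. Key disconnection: the two Cα–Cβ bonds (future C2–C3 and C2'–C3') ⇐ double Claisen–Schmidt aldol condensation of bis-acetophenone 8 with two 4-methoxybenzaldehyde 9.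
4. 8 ⇐ double ortho-lithiation/acetaldehyde addition/oxidation of biaryl 4; 4 (the 8,8' axis) ⇐ oxidative homocoupling of the ortho-lithiated MOM ether 2 of 3,4,5-trimethoxyphenol 1.
5. Ring order: rings A are bought, the biaryl axis is made first, rings B are attached by the aldol, both rings C are closed last; the MOM group marks the oxygen that becomes O1.

## Route

Step 1
Reactants: 1 3,4,5-trimethoxyphenol
Product: 2 1,2,3-trimethoxy-5-(methoxymethoxy)benzene
Conditions: MOMCl (1.5 equiv), i-Pr2NEt (2 equiv), CH2Cl2, 0 °C → rt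
Reagents that add atoms: chloromethyl methyl ether, COCCl
Why: O-alkylation of the phenol (MOM protection) installs a strong ortho-directing group that is orthogonal to the methyl ethers and labels the oxygen that will become O1.

Step 2
Reactants: 2 1,2,3-trimethoxy-5-(methoxymethoxy)benzene (two molecules)
Product: 4 2,2'-bis(methoxymethoxy)-4,4',5,5',6,6'-hexamethoxy-1,1'-biphenyl, via aryllithium 3 (not isolated)
Conditions: n-BuLi (1.1 equiv), TMEDA, THF, 0 °C, 1 h; then anhydrous CuCl2 (1.5 equiv), −78 °C → rt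
Reagents that add atoms: none
Why: Directed ortho-metalation takes place at the position flanked by OMOM and OMe (the two free ring positions are equivalent), and one-electron oxidation of the aryllithium by CuCl2 gives the symmetrical tetra-ortho-oxygenated biaryl by oxidative homocoupling.

Step 3
Reactants: 4 2,2'-bis(methoxymethoxy)-4,4',5,5',6,6'-hexamethoxy-1,1'-biphenyl; 5 acetaldehyde
Product: 7 1,1'-[2,2'-bis(methoxymethoxy)-4,4',5,5',6,6'-hexamethoxy-1,1'-biphenyl-3,3'-diyl]di(ethan-1-ol) (mixture of diastereomers), via dilithiobiaryl 6 (not isolated)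
Conditions: n-BuLi (3 equiv), TMEDA, THF, 0 °C → rt, 2 h; MeCHO (6 equiv), −78 → 0 °C; then H2O
Reagents that add atoms: acetaldehyde, CC=O
Why: Double directed ortho-metalation at the only remaining C–H of each ring (between OMOM and OMe, as in the 3,3'-dilithiation of MOM-protected biaryl diols) is followed by 1,2-addition to acetaldehyde, and the unselectively formed carbinol stereocentres are erased in step 4.

Step 4
Reactants: 7 1,1'-[2,2'-bis(methoxymethoxy)-4,4',5,5',6,6'-hexamethoxy-1,1'-biphenyl-3,3'-diyl]di(ethan-1-ol)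
Product: 8 1,1'-[2,2'-bis(methoxymethoxy)-4,4',5,5',6,6'-hexamethoxy-1,1'-biphenyl-3,3'-diyl]di(ethan-1-one)
Conditions: IBX (3 equiv), EtOAc, 75 °C
Reagents that add atoms: none
Why: IBX oxidation of the secondary benzylic alcohols to aryl methyl ketones runs under neutral conditions that leave MOM and methyl ethers untouched.

Step 5
Reactants: 8 1,1'-[2,2'-bis(methoxymethoxy)-4,4',5,5',6,6'-hexamethoxy-1,1'-biphenyl-3,3'-diyl]di(ethan-1-one); 9 4-methoxybenzaldehyde (3 equiv)
Product: 11 (2E,2'E)-1,1'-[2,2'-bis(methoxymethoxy)-4,4',5,5',6,6'-hexamethoxy-1,1'-biphenyl-3,3'-diyl]bis[3-(4-methoxyphenyl)prop-2-en-1-one], via bis-aldol adduct 10 (not isolated)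
Conditions: KOH (50% aq), EtOH/THF, rt, 48 h
Reagents that add atoms: 4-methoxybenzaldehyde, COc1ccc(C=O)cc1
Why: In this double crossed aldol (Claisen–Schmidt) condensation the methyl ketone enolates add to the non-enolisable aldehyde and E1cB dehydration gives the thermodynamic (E)-enones, forming both future C2–C3 bonds while the MOM ethers are stable to base.

Step 6
Reactants: 11 (2E,2'E)-bis-chalcone
Product: 12 1,1'-[2,2'-bis(methoxymethoxy)-4,4',5,5',6,6'-hexamethoxy-1,1'-biphenyl-3,3'-diyl]bis[3,3-dimethoxy-2-(4-methoxyphenyl)propan-1-one] (mixture of diastereomers)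
Conditions: Tl(NO3)3·3H2O (2.4 equiv), MeOH/CH2Cl2, rt, 2–4 h; filter TlNO3, NaHCO3 wash
Reagents that add atoms: methanol, CO
Why: Oxythallation of each enone is followed by a 1,2-shift of the electron-rich 4-methoxyphenyl group from Cβ to Cα with loss of monovalent thallium and capture of the oxocarbenium ion by methanol (McKillop–Taylor oxidative rearrangement of chalcones), and the unselectively formed Cα stereocentres become sp2 C3 in step 7.

Step 7
Reactants: 12 bis(3,3-dimethoxy-2-arylpropan-1-one)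
Product: 14 5,5',6,6',7,7'-hexamethoxy-3,3'-bis(4-methoxyphenyl)-4H,4'H-[8,8'-bichromene]-4,4'-dione, via bisphenol bis-acetal 13 (not isolated)
Conditions: conc. HCl, MeOH/THF, reflux, 3 h
Reagents that add atoms: none
Why: Acid-catalysed acetal exchange removes the MOM groups and the freed phenols attack the activated dimethyl acetals, losing two methanol per ring to give the 4-pyranones (isoflavone ring closure), and because the 5-oxygen stays methylated only the 8,8'-linked regioisomer can form.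

Step 8
Reactants: 14 bis-isoflavone octamethyl ether
Product: 15 5,5',6,6',7,7'-hexahydroxy-3,3'-bis(4-hydroxyphenyl)-4H,4'H-[8,8'-bichromene]-4,4'-dione (target)
Conditions: BBr3 (24 equiv, 1 M in CH2Cl2), CH2Cl2, −78 °C → rt, 24 h, Ar; then MeOH, H2O, 0 °C; degassed solvents, Sephadex LH-20
Reagents that add atoms: none
Why: BBr3 O-demethylation (Lewis-acid activated SN2 cleavage) removes all eight aryl methyl ethers without opening the chromone rings, so no Wessely–Moser isomerisation to the 6,6'-linked isomer can occur.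

## Compound list

1 | 3,4,5-trimethoxyphenol | COc1cc(O)cc(OC)c1OC | starting material
2 | 1,2,3-trimethoxy-5-(methoxymethoxy)benzene | COCOc1cc(OC)c(OC)c(OC)c1 | intermediate
3 | [2,3,4-trimethoxy-6-(methoxymethoxy)phenyl]lithium | [Li]c1c(OCOC)cc(OC)c(OC)c1OC | intermediate (not isolated)
4 | 2,2'-bis(methoxymethoxy)-4,4',5,5',6,6'-hexamethoxy-1,1'-biphenyl | COCOc1cc(OC)c(OC)c(OC)c1-c1c(OCOC)cc(OC)c(OC)c1OC | intermediate
5 | acetaldehyde | CC=O | starting material
6 | [2,2'-bis(methoxymethoxy)-4,4',5,5',6,6'-hexamethoxy-1,1'-biphenyl-3,3'-diyl]dilithium | [Li]c1c(OC)c(OC)c(OC)c(-c2c(OCOC)c([Li])c(OC)c(OC)c2OC)c1OCOC | intermediate (not isolated)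
7 | 1,1'-[2,2'-bis(methoxymethoxy)-4,4',5,5',6,6'-hexamethoxy-1,1'-biphenyl-3,3'-diyl]di(ethan-1-ol), mixture of diastereomers | CC(O)c1c(OC)c(OC)c(OC)c(-c2c(OCOC)c(C(C)O)c(OC)c(OC)c2OC)c1OCOC | intermediate
8 | 1,1'-[2,2'-bis(methoxymethoxy)-4,4',5,5',6,6'-hexamethoxy-1,1'-biphenyl-3,3'-diyl]di(ethan-1-one) | CC(=O)c1c(OC)c(OC)c(OC)c(-c2c(OCOC)c(C(C)=O)c(OC)c(OC)c2OC)c1OCOC | intermediate
9 | 4-methoxybenzaldehyde | COc1ccc(C=O)cc1 | starting material
10 | 1,1'-[2,2'-bis(methoxymethoxy)-4,4',5,5',6,6'-hexamethoxy-1,1'-biphenyl-3,3'-diyl]bis[3-hydroxy-3-(4-methoxyphenyl)propan-1-one], mixture of diastereomers | COc1ccc(C(O)CC(=O)c2c(OC)c(OC)c(OC)c(-c3c(OCOC)c(C(=O)CC(O)c4ccc(OC)cc4)c(OC)c(OC)c3OC)c2OCOC)cc1 | intermediate (not isolated)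
11 | (2E,2'E)-1,1'-[2,2'-bis(methoxymethoxy)-4,4',5,5',6,6'-hexamethoxy-1,1'-biphenyl-3,3'-diyl]bis[3-(4-methoxyphenyl)prop-2-en-1-one] | COc1ccc(/C=C/C(=O)c2c(OC)c(OC)c(OC)c(-c3c(OCOC)c(C(=O)/C=C/c4ccc(OC)cc4)c(OC)c(OC)c3OC)c2OCOC)cc1 | intermediate
12 | 1,1'-[2,2'-bis(methoxymethoxy)-4,4',5,5',6,6'-hexamethoxy-1,1'-biphenyl-3,3'-diyl]bis[3,3-dimethoxy-2-(4-methoxyphenyl)propan-1-one], mixture of diastereomers | COc1ccc(C(C(OC)OC)C(=O)c2c(OC)c(OC)c(OC)c(-c3c(OCOC)c(C(=O)C(C(OC)OC)c4ccc(OC)cc4)c(OC)c(OC)c3OC)c2OCOC)cc1 | intermediate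
13 | 1,1'-[2,2'-dihydroxy-4,4',5,5',6,6'-hexamethoxy-1,1'-biphenyl-3,3'-diyl]bis[3,3-dimethoxy-2-(4-methoxyphenyl)propan-1-one], mixture of diastereomers | COc1ccc(C(C(OC)OC)C(=O)c2c(OC)c(OC)c(OC)c(-c3c(O)c(C(=O)C(C(OC)OC)c4ccc(OC)cc4)c(OC)c(OC)c3OC)c2O)cc1 | intermediate (not isolated)
14 | 5,5',6,6',7,7'-hexamethoxy-3,3'-bis(4-methoxyphenyl)-4H,4'H-[8,8'-bichromene]-4,4'-dione | COc1ccc(-c2coc3c(-c4c(OC)c(OC)c(OC)c5c(=O)c(-c6ccc(OC)cc6)coc45)c(OC)c(OC)c(OC)c3c2=O)cc1 | intermediate
15 | 5,5',6,6',7,7'-hexahydroxy-3,3'-bis(4-hydroxyphenyl)-4H,4'H-[8,8'-bichromene]-4,4'-dione | O=c1c(-c2ccc(O)cc2)coc2c(-c3c(O)c(O)c(O)c4c(=O)c(-c5ccc(O)cc5)coc34)c(O)c(O)c(O)c12 | target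

## Step count and risks

Total step count: 8. Longest linear sequence: 8 steps (1 → 15); acetaldehyde 5 and 4-methoxybenzaldehyde 9 enter as purchased materials.

Three steps most likely to fail:

**Step 2 (oxidative homocoupling to a tetra-ortho-substituted biaryl).** Protonation back to 2 or chlorination can erode the yield. The fallback sets out from 2 and comes back at 4. Compound 2 is lithiated exactly as before (aryllithium 3) but quenched with I2 to give the aryl iodide 2-iodo-3,4,5-trimethoxy-1-(methoxymethoxy)benzene F1. F1 is then dimerised by a classical Ullmann reductive homocoupling with activated zerovalent copper (Cu bronze, DMF, 150 °C, or neat at about 210 °C). This replaces oxidation of an organometallic by reductive coupling of an aryl halide, the long-established way to 2,2',6,6'-tetraalkoxybiphenyls, and delivers 4.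

**Step 6 (double oxidative rearrangement with Tl(NO3)3).** Nitric acid formed in the flask may unmask a phenol that trivalent thallium can over-oxidise, and two rearrangements must both succeed. The fallback sets out from 11 and comes back at 14. Weitz–Scheffer epoxidation of 11 (30% H2O2, NaOH, MeOH/THF, 0 °C → rt) gives the bis(epoxy ketone) [2,2'-bis(methoxymethoxy)-4,4',5,5',6,6'-hexamethoxy-1,1'-biphenyl-3,3'-diyl]bis{[trans-3-(4-methoxyphenyl)oxiran-2-yl]methanone} F2. BF3·OEt2 (CH2Cl2, 0 °C) opens each epoxide at the anisyl-stabilised benzylic carbon and triggers a 1,2-aroyl shift (Meinwald-type rearrangement). The product is the bis(α-formyl deoxybenzoin) 3,3'-[2,2'-bis(methoxymethoxy)-4,4',5,5',6,6'-hexamethoxy-1,1'-biphenyl-3,3'-diyl]bis[2-(4-methoxyphenyl)-3-oxopropanal] F3, which has the same carbon skeleton as 12 with free aldehydes. HCl in MeOH at reflux then removes the MOM groups and cyclodehydrates to 14; any MOM loss already under BF3 is harmless because it leads to the same product.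

**Step 8 (eightfold demethylation to an air-sensitive pyrogallol-type octaphenol).** Incomplete cleavage and oxidation during isolation are the dangers. The fallback sets out from 14 and comes back at 15. The ether cleavage is run as before (BBr3, or AlBr3/EtSH if the 7- and 4'-methyl ethers resist), but the free phenol is not isolated. The quenched, concentrated crude is acetylated at once (Ac2O, pyridine, DMAP, rt) to the air-stable, chromatographable octaacetate 3,3'-bis(4-acetoxyphenyl)-4,4'-dioxo-4H,4'H-[8,8'-bichromene]-5,5',6,6',7,7'-hexayl hexaacetate F4. F4 is purified on silica or by crystallisation, and under-demethylated material is separated at this stage. Acid-catalysed methanolysis (degassed HCl/MeOH, rt, Ar) then releases pure 15 with only volatile by-products.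

## Further compounds

F1 | step 2 | 2-iodo-3,4,5-trimethoxy-1-(methoxymethoxy)benzene | COCOc1cc(OC)c(OC)c(OC)c1I
F2 | step 6 | [2,2'-bis(methoxymethoxy)-4,4',5,5',6,6'-hexamethoxy-1,1'-biphenyl-3,3'-diyl]bis{[trans-3-(4-methoxyphenyl)oxiran-2-yl]methanone}, mixture of diastereomers | COc1ccc(C2OC2C(=O)c2c(OC)c(OC)c(OC)c(-c3c(OCOC)c(C(=O)C4OC4c4ccc(OC)cc4)c(OC)c(OC)c3OC)c2OCOC)cc1
F3 | step 6 | 3,3'-[2,2'-bis(methoxymethoxy)-4,4',5,5',6,6'-hexamethoxy-1,1'-biphenyl-3,3'-diyl]bis[2-(4-methoxyphenyl)-3-oxopropanal], mixture of diastereomers | COc1ccc(C(C=O)C(=O)c2c(OC)c(OC)c(OC)c(-c3c(OCOC)c(C(=O)C(C=O)c4ccc(OC)cc4)c(OC)c(OC)c3OC)c2OCOC)cc1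
F4 | step 8 | 3,3'-bis(4-acetoxyphenyl)-4,4'-dioxo-4H,4'H-[8,8'-bichromene]-5,5',6,6',7,7'-hexayl hexaacetate | CC(=O)Oc1ccc(-c2coc3c(-c4c(OC(C)=O)c(OC(C)=O)c(OC(C)=O)c5c(=O)c(-c6ccc(OC(C)=O)cc6)coc45)c(OC(C)=O)c(OC(C)=O)c(OC(C)=O)c3c2=O)cc1
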